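The route rests on cutting the 2,3-dihydrofuran ring (O, C4, C5, C6, C7), which bridges the ten-membered carbocycle C1–C10, at C5–C6 and C7–O. That ring is the formal [3+2] adduct of a ketocarbene (O=C4–C5) and the terminal C6=C7 alkene of the dienol ester C6=C7–C8=C9–O of the butenolide ring. One rhodium carbenoid reaction therefore closes carbocycle and dihydrofuran together and creates C7. Its precursor 23 is an open chain. It is a C5 diazoketone with C3 as a silyl ether, joined through C1 to an E-(2-methylallylidene)butenolide made stereospecifically from an alkyne. C1 already bears the methacrylate, which deactivates C1–H toward insertion.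

Key step: step 17

Numbering:
- C1 is the CH bearing the methacrylate, C2 the CH2, C3 the tertiary carbinol carbon and C4 the enol-ether carbon.
- C5 is the vinylic CH, C6 the ring CH2, C7 the methyl-bearing ether carbon and C8 the vinylic CH.
- C9 is the enol-lactone carbon, C10 and C11 are the butenolide beta and alpha carbons, C12 is the lactone carbonyl and C13 the CH2OAc carbon.

Structure check: the target is 1S,3R,7S, and C8=C9 is E (C7 cis to C10, trans to the lactone oxygen). In a flat drawing of the carbocycle, O1, O3 and the C7 methyl group lie on one face and the ether bridge on the other.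

Assumption: compounds 1, 4 and 16 are purchased, and diazomethane is used as a freshly prepared ethereal solution.

Remark: from step 11 onward everything is kept at or below 40 °C and in the dark. The triene C6=C7–C8=C9–C10=C11 has a cis central double bond and could isomerise or undergo a six-electron electrocyclisation.

Step 1
Reactants: 1 (R)-citramalic acid
Product: 2 2-[(4R)-2,2,4-trimethyl-5-oxo-1,3-dioxolan-4-yl]acetic acid
Conditions: Me2C(OMe)2, p-TsOH·H2O (cat.), acetone, rt
Reagents that add atoms: 2,2-dimethoxypropane COC(C)(C)OC
Why: In this acid-catalysed acetalisation the alpha-hydroxy acid pair (C3–OH and the C4 carboxyl) closes the favoured five-membered dioxolanone, which masks both groups at once, leaves the C1 carboxyl free and does not touch the C3 stereocentre taken from the chiral pool.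

Step 2
Reactants: 2 dioxolanone acid
Product: 3 N-methoxy-N-methyl-2-[(4R)-2,2,4-trimethyl-5-oxo-1,3-dioxolan-4-yl]acetamide
Conditions: MeNH(OMe)·HCl, EDC·HCl, N-methylmorpholine, CH2Cl2, 0 °C to rt
Reagents that add atoms: N,O-dimethylhydroxylamine hydrochloride CNOC.Cl
Why: Carbodiimide amidation gives the Weinreb amide, the acyl donor that stops at the ketone stage in step 5, and the hindered dioxolanone carbonyl does not react with this weakly nucleophilic amine.

Step 3
Reactants: 4 furan-3-ylmethanol
Product: 5 tert-butyl(furan-3-ylmethoxy)dimethylsilane
Conditions: TBSCl, imidazole, CH2Cl2, rt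
Reagents that add atoms: tert-butyldimethylsilyl chloride CC(C)(C)[Si](C)(C)Cl
Why: Standard silylation of a primary alcohol loads the silyl group that is moved to carbon in step 4.

Step 4
Reactants: 5 silyl ether
Product: 6 [2-(tert-butyldimethylsilyl)furan-3-yl]methanol
Conditions: n-BuLi, HMPA (or DMPU), THF, −78 °C to rt; H2O
Reagents that add atoms: none
Why: Lithiation at the furan alpha position next to the side chain is followed by a retro-Brook type [1,4] oxygen-to-carbon silyl shift driven by alkoxide formation, which puts silicon on the future C12 and frees the hydroxymethyl group as a directing group.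

Step 5
Reactants: 6 [2-(tert-butyldimethylsilyl)furan-3-yl]methanol; 3 Weinreb amide
Product: 9 C1 ketone {2-(tert-butyldimethylsilyl)-4-[2-((4R)-2,2,4-trimethyl-5-oxo-1,3-dioxolan-4-yl)acetyl]furan-3-yl}methyl acetate, via dilithiated furan 7 (not isolated), via tetrahedral dilithium adduct 8 (not isolated)
Conditions: n-BuLi (2.2 equiv), DME, 0 °C; 3, THF, −78 °C; Ac2O, −78 to 0 °C; H2O
Reagents that add atoms: acetic anhydride CC(=O)OC(C)=O; n-butyllithium [Li]CCCC (lithium in 7 and 8 only)
Why: Alkoxide-directed lithiation takes the beta position (future C10) because the neighbouring alpha position is blocked by silicon, the aryllithium adds to the unhindered chelating amide faster than to the neopentyl-type dioxolanone carbonyl at −78 °C (Weinreb ketone synthesis), and acetic anhydride caps the primary alkoxide before the adduct is hydrolysed.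

Step 6
Reactants: 9 C1 ketone
Product: 10 (1S)-alcohol {2-(tert-butyldimethylsilyl)-4-[(1S)-1-hydroxy-2-((4R)-2,2,4-trimethyl-5-oxo-1,3-dioxolan-4-yl)ethyl]furan-3-yl}methyl acetate
Conditions: (R)-2-methyl-CBS-oxazaborolidine (cat.), BH3·SMe2, THF, −30 °C; MeOH
Reagents that add atoms: none
Why: In this Corey–Bakshi–Shibata reduction the substituted furyl group acts as the large and the CH2 group as the small substituent, so the (R)-catalyst should give the 1S alcohol under reagent control, and borane at low temperature leaves acetate and dioxolanone alone.

Step 7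
Reactants: 10 (1S)-alcohol
Product: 11 C1 triethylsilyl ether of 10
Conditions: TESOTf, 2,6-lutidine, CH2Cl2, −78 °C
Reagents that add atoms: triethylsilyl triflate CC[Si](CC)(CC)OS(=O)(=O)C(F)(F)F
Why: Silylation with the triflate and a hindered base is fast at −78 °C, so the C1 hydroxyl is capped before it can translactonise onto the dioxolanone carbonyl.

Step 8
Reactants: 11 silylfuran
Product: 12 5-hydroxybutenolide (C12 lactone carbonyl; C9 hemiacetal as an epimer mixture; C11 CH2OAc; C10 side chain unchanged)
Conditions: O2, tetraphenylporphyrin (cat.), visible light, CH2Cl2, −78 °C; then H2O, THF, rt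
Reagents that add atoms: dioxygen O=O
Why: [4+2] photooxygenation of the furan with singlet oxygen gives an endoperoxide in which silicon migrates from C12 to peroxide oxygen, so the carbonyl appears regiospecifically at C12 and the hemiacetal at C9 (silyl-directed furan to hydroxybutenolide oxidation), with C9 and C12 locked cis on C10=C11.

Step 9
Reactants: 12 5-hydroxybutenolide
Product: 14 diacid (1S,3R) in which the C12 carboxyl is cis to the C9 ethynyl group on C10=C11; C13 hydroxymethyl; C1 OTES; C3 OH; C4 carboxyl, via enynoic acid C4 methyl ester 13 (not isolated)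
Conditions: MeC(O)C(N2)P(O)(OMe)2, K2CO3, MeOH, 0 °C to rt; then LiOH, H2O, rt; 1 M HCl to pH 4, 0 °C
Reagents that add atoms: Ohira–Bestmann reagent CC(=O)C(=[N+]=[N-])P(=O)(OC)OC; methanol CO (methyl ester of 13 only); lithium hydroxide [Li+].[OH-]
Why: In basic methanol the pseudo-acid opens to the cis formyl carboxylate, which undergoes Seyferth–Gilbert homologation with the Ohira–Bestmann reagent as lactols and 2-formylbenzoic acid type pseudo-acids do, while the same medium removes the temporary acetate and methanolyses the dioxolanone, hydroxide then saponifies the alpha-hydroxy ester, and the tetrasubstituted alkene keeps carboxyl and ethynyl cis.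

Step 10
Reactants: 14 diacid
Product: 15 (E)-5-(iodomethylene)butenolide (iodine trans to the ring oxygen and cis to C10; C13 OH; C1 OTES; C3 OH; C4 carboxyl)
Conditions: I2, NaHCO3, MeCN, 0 °C to rt, dark
Reagents that add atoms: iodine [I][I]
Why: In this iodolactonisation of a cis-2-en-4-ynoic acid the C12 carboxylate attacks the internal carbon of the iodonium-activated terminal alkyne in the 5-exo-dig mode and anti to iodine, which fixes the E geometry whatever the thermodynamic preference, while the C4 carboxylate would need a seven-membered ring and stays out.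

Step 11
Reactants: 15 (E)-iodide; 16 tributyl(prop-1-en-2-yl)stannane
Product: 17 (E)-5-(2-methylprop-2-en-1-ylidene)butenolide (C13 OH; C1 OTES; C3 OH; C4 carboxyl)
Conditions: Pd2(dba)3 (5 mol%), AsPh3 (20 mol%), i-Pr2NEt, NMP, rt, dark
Reagents that add atoms: 16 tributyl(prop-1-en-2-yl)stannane C=C(C)[Sn](CCCC)(CCCC)CCCC
Why: Stille coupling proceeds with retention at the alkenyl iodide, so the isopropenyl group takes the position cis to C10 and the E-dienol ester forms without equilibration, the neutral room-temperature conditions spare the enol lactone, and the free allylic alcohol is inert to zerovalent palladium.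

Step 12
Reactants: 17 allylic alcohol
Product: 18 C13 acetate of 17
Conditions: Ac2O (1.2 equiv), pyridine, CH2Cl2, 0 °C; H2O
Reagents that add atoms: acetic anhydride CC(=O)OC(C)=O
Why: Acylation discriminates on steric grounds, so the primary allylic C13 hydroxyl is esterified, the tertiary C3 hydroxyl is not, and any mixed anhydride at C4 is hydrolysed on aqueous work-up.

Step 13
Reactants: 18 hydroxy acid
Product: 19 C3 triethylsilyl ether and C4 triethylsilyl ester of 18
Conditions: TESOTf (2.4 equiv), 2,6-lutidine, CH2Cl2, −78 to −20 °C
Reagents that add atoms: triethylsilyl triflate CC[Si](CC)(CC)OS(=O)(=O)C(F)(F)F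
Why: Silyl triflate silylation covers the tertiary C3 hydroxyl, which would otherwise undergo O–H insertion in step 17, and turns the acid into a silyl ester that can be activated without acid.

Step 14
Reactants: 19 silyl ester
Product: 21 C5 diazoketone (C1 OTES; C3 OTES; C13 OAc; E-dienol ester), via acid chloride 20 (not isolated)
Conditions: (COCl)2, DMF (cat.), CH2Cl2, 0 °C; evaporate; CH2N2, Et2O, −10 to 0 °C, 30 min; purge with nitrogen gas
Reagents that add atoms: oxalyl chloride ClC(=O)C(Cl)=O (chlorine in 20 only); diazomethane C=[N+]=[N-]
Why: A silyl ester reacts with oxalyl chloride and catalytic DMF to give the acid chloride with chlorosilane instead of HCl as by-product, and this acid chloride, which has no alpha hydrogen and cannot form a ketene, acylates diazomethane (first stage of the Arndt–Eistert sequence) much faster than diazomethane adds to the twisted donor-substituted triene, which is why the methacrylate, a fast dipolarophile, is not yet present.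

Step 15
Reactants: 21 bis(silyl ether) diazoketone
Product: 22 C1 alcohol (C3 OTES retained)
Conditions: PPTS (cat.), MeOH/CH2Cl2, 0 °C
Reagents that add atoms: none
Why: Acid-catalysed methanolysis of silyl ethers is governed by steric access to silicon, so the secondary C1 ether should be cleaved ahead of the tertiary C3 ether, and pyridinium tosylate is too weak an acid to protonate the diazoketone.

Step 16
Reactants: 22 C1 alcohol
Product: 23 cyclisation precursor (C1 methacrylate; C3 OTES; C5 diazoketone; C13 OAc; E-(2-methylallylidene)butenolide)
Conditions: methacrylic anhydride, Et3N, DMAP (cat.), CH2Cl2, 0 °C to rt, dark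
Reagents that add atoms: methacrylic anhydride C=C(C)C(=O)OC(=O)C(C)=C
Why: DMAP-catalysed acylation of the only free hydroxyl under basic conditions, which diazoketones tolerate, installs the final ester before the key step, so that C1–H is deactivated and no selective acylation is needed afterwards.

Step 17
Reactants: 23 cyclisation precursor
Product: 24 bridged bicyclic dienol ether (ten-membered carbocycle and 2,3-dihydrofuran closed; 1S,3R,7S; C3 OTES)
Conditions: Rh2(OAc)4 (5 mol%), degassed CH2Cl2, 40 °C, syringe-pump addition of 23 over 16 h, final concentration about 1 mM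
Reagents that add atoms: none
Why: Proposed new method: Rh2(OAc)4 (divalent rhodium) releases N2 from 23 and gives an electrophilic carbenoid at C5, which is attacked by the unhindered terminal carbon C6 of the dienol ester (the lactone oxygen pushes electron density through C9=C8–C7=C6); the zwitterion so formed, a C4 enolate facing a C7 cation delocalised over C8, C9 and the lactone oxygen, collapses by O-alkylation, and a donor–acceptor vinylcyclopropane formed instead would reach the same product by Cloke–Wilson rearrangement. The closest known reaction types are the rhodium- or copper-catalysed formal [3+2] additions of alpha-diazo ketones to enol ethers and dienes that give 2,3-dihydrofurans and the macrocyclising carbenoid cyclopropanations run under slow addition; their combination in one ring-forming event has no precedent. The ten-membered carbocycle closes in the 10-endo-trig mode (C5–C6 bond, both alkene carbons end up in the ring) and the dihydrofuran closes in the 5-exo-trig mode (enolate oxygen onto C7, the C7–C8 pi bond stays outside the new ring). C7 is the only new stereocentre and is under substrate control: dipole minimisation should hold the C4 oxygen anti to the C3–O bond, that is on the ring face opposite to the C1 and C3 oxygens, from where it bonds to C7 to give 7S with the methyl group on the face of those oxygens; this control is unproven, and the matched enantiomer of Rh2(PTTL)4 is the lever if it is weak. The step needs the remote alkene to win over insertion, ylide formation and dimerisation: the C3 hydroxyl is silylated, the acyloxy group and the electron-poor C10 deactivate C1–H toward 1,5-insertion and make O1 a poor ylide donor, the methacrylate alkene is electron-poor, the E geometry turns C6 toward the tether, and slow addition at high dilution suppresses carbene dimers.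

Step 18
Reactants: 24 C3 silyl ether
Product: 25 target CNP0394509.2
Conditions: TBAF/AcOH (1:1), THF, 0 °C
Reagents that add atoms: none
Why: Fluoride-induced desilylation buffered with acetic acid is close to neutral, so the acid-labile cyclic enol ether and the base-labile acetate, methacrylate and enol lactone should survive, and no stereocentre is touched.

Compound list

1 | (R)-citramalic acid | OC(=O)C[C@@](C)(O)C(=O)O | starting material
2 | 2-[(4R)-2,2,4-trimethyl-5-oxo-1,3-dioxolan-4-yl]acetic acid | OC(=O)C[C@@]1(C)OC(C)(C)OC1=O | intermediate
3 | Weinreb amide of 2 | CON(C)C(=O)C[C@@]1(C)OC(C)(C)OC1=O | intermediate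
4 | furan-3-ylmethanol | OCc1ccoc1 | starting material
5 | tert-butyl(furan-3-ylmethoxy)dimethylsilane | CC(C)(C)[Si](C)(C)OCc1ccoc1 | intermediate
6 | [2-(tert-butyldimethylsilyl)furan-3-yl]methanol | CC(C)(C)[Si](C)(C)c1occc1CO | intermediate
7 | 6 lithiated at the ring beta carbon and at oxygen | CC(C)(C)[Si](C)(C)c1occ([Li])c1CO[Li] | intermediate
8 | dilithium tetrahedral adduct of 7 to 3 | CC(C)(C)[Si](C)(C)c1occ(C(O[Li])(N(C)OC)C[C@@]2(C)OC(C)(C)OC2=O)c1CO[Li] | intermediate
9 | C1 ketone, C13 acetate, silylfuran, dioxolanone | CC(C)(C)[Si](C)(C)c1occ(C(=O)C[C@@]2(C)OC(C)(C)OC2=O)c1COC(C)=O | intermediate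
10 | (1S)-alcohol from 9 | CC(C)(C)[Si](C)(C)c1occ([C@@H](O)C[C@@]2(C)OC(C)(C)OC2=O)c1COC(C)=O | intermediate
11 | C1 triethylsilyl ether of 10 | CC(C)(C)[Si](C)(C)c1occ([C@@H](O[Si](CC)(CC)CC)C[C@@]2(C)OC(C)(C)OC2=O)c1COC(C)=O | intermediate
12 | 5-hydroxybutenolide, C9 epimers | CC(=O)OCC1=C([C@@H](O[Si](CC)(CC)CC)C[C@@]2(C)OC(C)(C)OC2=O)C(O)OC1=O | intermediate
13 | enynoic acid with C4 methyl ester, C3 OH, C13 OH | OC(=O)/C(CO)=C(\C#C)[C@@H](O[Si](CC)(CC)CC)C[C@@](C)(O)C(=O)OC | intermediate
14 | enynoic diacid, C12 carboxyl cis to ethynyl | OC(=O)/C(CO)=C(\C#C)[C@@H](O[Si](CC)(CC)CC)C[C@@](C)(O)C(=O)O | intermediate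
15 | (E)-5-(iodomethylene)butenolide acid | OCC1=C([C@@H](O[Si](CC)(CC)CC)C[C@@](C)(O)C(=O)O)/C(=C\I)OC1=O | intermediate
16 | tributyl(prop-1-en-2-yl)stannane | C=C(C)[Sn](CCCC)(CCCC)CCCC | starting material
17 | (E)-5-(2-methylallylidene)butenolide acid, C13 OH | OCC1=C([C@@H](O[Si](CC)(CC)CC)C[C@@](C)(O)C(=O)O)/C(=C\C(C)=C)OC1=O | intermediate
18 | C13 acetate of 17 | CC(=O)OCC1=C([C@@H](O[Si](CC)(CC)CC)C[C@@](C)(O)C(=O)O)/C(=C\C(C)=C)OC1=O | intermediate
19 | C3 OTES ether and C4 TES ester of 18 | CC(=O)OCC1=C([C@@H](O[Si](CC)(CC)CC)C[C@@](C)(O[Si](CC)(CC)CC)C(=O)O[Si](CC)(CC)CC)/C(=C\C(C)=C)OC1=O | intermediate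
20 | C4 acid chloride | CC(=O)OCC1=C([C@@H](O[Si](CC)(CC)CC)C[C@@](C)(O[Si](CC)(CC)CC)C(Cl)=O)/C(=C\C(C)=C)OC1=O | intermediate
21 | C5 diazoketone, C1 and C3 OTES | CC(=O)OCC1=C([C@@H](O[Si](CC)(CC)CC)C[C@@](C)(O[Si](CC)(CC)CC)C(=O)C=[N+]=[N-])/C(=C\C(C)=C)OC1=O | intermediate
22 | C5 diazoketone, C1 OH, C3 OTES | CC(=O)OCC1=C([C@@H](O)C[C@@](C)(O[Si](CC)(CC)CC)C(=O)C=[N+]=[N-])/C(=C\C(C)=C)OC1=O | intermediate
23 | key-step precursor, C1 methacrylate, C3 OTES | C=C(C)C(=O)O[C@H](C1=C(COC(C)=O)C(=O)O/C1=C/C(C)=C)C[C@@](C)(O[Si](CC)(CC)CC)C(=O)C=[N+]=[N-] | intermediate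
24 | key-step product, bridged dienol ether, C3 OTES | C=C(C)C(=O)O[C@H]1C[C@@](C)(O[Si](CC)(CC)CC)C2=CC[C@@](C)(/C=C3/OC(=O)C(COC(C)=O)=C31)O2 | intermediate
25 | CNP0394509.2 | C=C(C)C(=O)O[C@H]1C[C@@](C)(O)C2=CC[C@@](C)(/C=C3/OC(=O)C(COC(C)=O)=C31)O2 | target

Total step count: 18.
Longest linear sequence: 16 steps (from 4 or from 1 to 25).

Steps most likely to fail

**1. Step 17.**
- The carbenoid may be consumed before the strained ring can close, by dimerisation, by insertion into C–H bonds of the triethylsilyl group, or by capture at a carbonyl oxygen.
- The enolate may also close on the wrong face of C7.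

The fallback sets out from 23 and comes back at 24. It separates the two bond formations into two known reaction types.
- Slow addition of 23 to [Cu(MeCN)4]PF6 (monovalent copper) in CH2Cl2 would perform a macrocyclising carbenoid cyclopropanation of the terminal alkene and give the macrocyclic vinylcyclopropyl ketone F1, which is isolated.
- This donor–acceptor cyclopropane would then be opened at C5–C7 and reclosed through oxygen by a Cloke–Wilson rearrangement (MgI2 in CH2Cl2 or gentle warming below 60 °C) to give 24.

**2. Step 11.**
- Oxidative addition and transmetalation at the crowded alkenyl iodide may be slow.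
- The free acid may protodestannylate the reagent.
- Reversible addition of nucleophiles at C8 may erode the E geometry.

The fallback sets out from 14 and comes back at 17. It bypasses the iodide.
- 2-Bromopropene, Pd(PPh3)4 and K2CO3 in DMF at 40 °C give an isopropenylpalladium bromide (divalent palladium) that activates the alkyne.
- The C12 carboxylate adds anti to palladium, and reductive elimination places the isopropenyl group trans to the ring oxygen.
- This known cyclisation–coupling of alkynoic acids passes through no compound outside the list (none F0).

**3. Step 15.**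
- The discrimination between the crowded secondary C1 silyl ether and the tertiary C3 silyl ether may be poor, with partial loss of both groups.

The fallback sets out from 21 and comes back at 23. It gives up selective deprotection in favour of selective acylation.
- TBAF/AcOH removes both silyl ethers and gives the diol diazoketone F2.
- Methacrylic anhydride, Et3N and DMAP acylate only the secondary hydroxyl and give the C3-hydroxy methacrylate F3.
- Et3SiCl, imidazole and DMAP in DMF re-silylate the tertiary hydroxyl to give 23.

Further compounds

F1 | step 17 | macrocyclic vinylcyclopropyl ketone (C5–C6–C7 cyclopropane cis-fused to a nine-membered ring, C3 OTES) | C=C(C)C(=O)O[C@H]1C[C@@](C)(O[Si](CC)(CC)CC)C(=O)[C@H]2C[C@@]2(C)/C=C3/OC(=O)C(COC(C)=O)=C31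
F0 | step 11 | none | none
F2 | step 15 | diol diazoketone (C1 OH, C3 OH) | CC(=O)OCC1=C([C@@H](O)C[C@@](C)(O)C(=O)C=[N+]=[N-])/C(=C\C(C)=C)OC1=O
F3 | step 15 | C3-hydroxy methacrylate (C1 methacrylate, C3 OH, C5 diazoketone) | C=C(C)C(=O)O[C@H](C1=C(COC(C)=O)C(=O)O/C1=C/C(C)=C)C[C@@](C)(O)C(=O)C=[N+]=[N-]
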